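**Plan**

1. Retrosynthesis: first the fourteen benzyl ethers and three blocking bromines are removed. Then the interflavan bond C4(upper)–C6(lower) is cut to an upper C4 cation and 8-bromo-epicatechin gallate. Last, the upper pyran ring is cut across O1–C2 and C3–C4 into a ring A ortho-quinone methide and a (Z)-styryl gallate.
2. Enabling feature: in the upper unit the phenolic O1 on C8a is ortho to the benzylic C4 on C4a, so ring A can be raised to an ortho-quinone methide (O1=C8a–C4a=C4). C2 is benzylic to catechol ring B and therefore takes the oxygen.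
3. Forward, three fragments: the lower unit from (−)-epicatechin (benzylation, C8 bromination, galloylation); the 2π partner from 3,4-bis(benzyloxy)benzaldehyde (alkyne, then Z-selective addition of the gallic acid); the methide precursor from 3,5-bis(benzyloxy)phenol (ortho-formylation, dibromination).
4. Upper ring C arises in the hetero-Diels–Alder step with the gallate already in place and OMe on C4. The lower unit is then joined at C4, and one hydrogenolysis removes every helper.
5. Stereochemistry: lower C2/C3 come from the chiral pool. Upper C2/C3 are cis from the Z alkene, with absolute sense from a chiral Brønsted acid. Upper C4 comes from attack anti to the participating 3-O-galloyl group. Because the lower unit is enantiopure, any residual antipode of the upper unit becomes a separable diastereomer.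

Key step: step 8

Remark: the sense of induction of the chiral acid in step 8 cannot be derived with certainty; the catalyst antipode that delivers the (2R,3R) adduct is meant.

**Route**

Step 1
Reactants: 1 (−)-epicatechin
Product: 2 (2R,3R)-5,7-bis(benzyloxy)-2-[3,4-bis(benzyloxy)phenyl]chroman-3-ol
Conditions: BnBr (4.4 equiv), K2CO3, DMF, 0 °C to rt
Reagents that add atoms: benzyl bromide, BrCc1ccccc1
Why: Williamson etherification of the four phenols, which are far more acidic than the secondary 3-OH, so the alcohol stays free and no stereocentre is touched.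

Step 2
Reactants: 2 (2R,3R)-5,7-bis(benzyloxy)-2-[3,4-bis(benzyloxy)phenyl]chroman-3-ol
Product: 3 (2R,3R)-5,7-bis(benzyloxy)-2-[3,4-bis(benzyloxy)phenyl]-8-bromochroman-3-ol
Conditions: NBS (1.0 equiv), CH2Cl2, −78 °C to rt
Reagents that add atoms: N-bromosuccinimide, O=C1CCC(=O)N1Br
Why: Electrophilic aromatic bromination goes to C8, the most nucleophilic position of ring A, which blocks it so that only C6 can react later.

Step 3
Reactants: 3 (2R,3R)-5,7-bis(benzyloxy)-2-[3,4-bis(benzyloxy)phenyl]-8-bromochroman-3-ol; 4 3,4,5-tris(benzyloxy)benzoic acid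
Product: 5 (2R,3R)-5,7-bis(benzyloxy)-2-[3,4-bis(benzyloxy)phenyl]-8-bromochroman-3-yl 3,4,5-tris(benzyloxy)benzoate
Conditions: 4 (1.5 equiv), DCC, DMAP, CH2Cl2, rt
Reagents that add atoms: none
Why: Steglich esterification acylates the axial 3-OH through the DMAP-activated acyl donor with retention, since no bond to C3 is broken.

Step 4
Reactants: 6 3,4-bis(benzyloxy)benzaldehyde
Product: 7 4-ethynyl-1,2-bis(benzyloxy)benzene
Conditions: dimethyl (1-diazo-2-oxopropyl)phosphonate, K2CO3, MeOH/THF, rt
Reagents that add atoms: dimethyl (1-diazo-2-oxopropyl)phosphonate, CC(=O)C(=[N+]=[N-])P(=O)(OC)OC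
Why: Seyferth–Gilbert homologation in the Ohira–Bestmann variant turns the aryl aldehyde into the terminal alkyne under mild base that leaves the benzyl ethers alone.

Step 5
Reactants: 7 4-ethynyl-1,2-bis(benzyloxy)benzene; 4 3,4,5-tris(benzyloxy)benzoic acid
Product: 8 (Z)-2-[3,4-bis(benzyloxy)phenyl]ethenyl 3,4,5-tris(benzyloxy)benzoate
Conditions: Ru(C4H7)2(Ph2P(CH2)4PPh2) (bis(2-methylallyl)[1,4-bis(diphenylphosphino)butane]ruthenium, divalent ruthenium, 2 mol %), toluene, 65 °C
Reagents that add atoms: none
Why: Ruthenium-catalysed anti-Markovnikov hydro-oxycarbonylation of a terminal alkyne proceeds through a ruthenium vinylidene attacked by the carboxylate at the α-carbon, and protonolysis should give the (Z)-enol ester.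

Step 6
Reactants: 9 3,5-bis(benzyloxy)phenol
Product: 10 2,4-bis(benzyloxy)-6-hydroxybenzaldehyde
Conditions: MgCl2, Et3N, (CH2O)n, MeCN, reflux; then 1 M HCl
Reagents that add atoms: paraformaldehyde (formaldehyde), C=O
Why: Casnati–Skattebøl formylation delivers formaldehyde within the magnesium phenoxide chelate, so only the position ortho to the phenol is formylated, and a second formaldehyde oxidises the benzylic alkoxide to the aldehyde.

Step 7
Reactants: 10 2,4-bis(benzyloxy)-6-hydroxybenzaldehyde
Product: 11 2,4-bis(benzyloxy)-3,5-dibromo-6-hydroxybenzaldehyde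
Conditions: NBS (2.1 equiv), DMF, 0 °C to rt
Reagents that add atoms: N-bromosuccinimide, O=C1CCC(=O)N1Br
Why: Electrophilic aromatic bromination fills the two remaining ring positions, each activated by three oxygen substituents and only meta to the formyl group, installing the blocking groups for steps 8 and 9.

Step 8
Reactants: 11 2,4-bis(benzyloxy)-3,5-dibromo-6-hydroxybenzaldehyde; 8 (Z)-2-[3,4-bis(benzyloxy)phenyl]ethenyl 3,4,5-tris(benzyloxy)benzoate
Product: 14 (2R,3R,4R)-5,7-bis(benzyloxy)-2-[3,4-bis(benzyloxy)phenyl]-6,8-dibromo-4-methoxychroman-3-yl 3,4,5-tris(benzyloxy)benzoate, via dimethyl acetal 12 (not isolated), via 4-methoxy ortho-quinone methide 13 (not isolated)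
Conditions: 8 (1.5 equiv), HC(OMe)3 (1.5 equiv), 3,3'-bis(2,4,6-triisopropylphenyl)-1,1'-binaphthyl-2,2'-diyl N-(trifluoromethylsulfonyl)phosphoramide (10 mol %, enantiomer as required for 14), 4 Å MS, CH2Cl2, −40 °C to 0 °C
Reagents that add atoms: trimethyl orthoformate, COC(OC)OC
Why: Proposed new method: the chiral acid converts 11 with HC(OMe)3 into acetal 12 and ionises it to the 4-methoxy ortho-quinone methide 13 (reacting as its O-protonated oxocarbenium form, hydrogen-bonded through the phenol OH to the phosphoramide anion), whose C4=C4a–C8a=O1 heterodiene adds the electron-rich alkene of 8 in an inverse-electron-demand hetero-Diels–Alder reaction, the ester-bearing carbon bonding to C4 and O1 to the carbon that carries the 3,4-bis(benzyloxy)phenyl group because this aryl group stabilises positive charge far better than the acyloxy group. The closest known reaction types are the acid-catalysed [4+2] addition of salicylaldehyde-acetal-derived ortho-quinone methides to enol ethers and other electron-rich alkenes giving 4-alkoxychromans, and the chiral N-triflylphosphoramide-catalysed [4+2] addition of ortho-hydroxybenzyl-alcohol-derived ortho-quinone methides to styrenes; an enol ester of a styrene as 2π partner and enantiocontrol over an acetal-derived methide have not been shown. Ring C closes in [4+2] mode in one kinetic step, asynchronously, the C3–C4 bond leading and the O1–C2 bond following as a 6-endo capture of the developing benzylic cation by the phenol oxygen. C2 and C3 are set cis by suprafacial addition across the Z alkene, their absolute configuration by the face of the ion pair that the catalyst leaves open combined with the endo approach (ring B and the ester under ring A), and C4 (expected cis to the ester from the E methide) is of no consequence because it is ionised in step 9. The step needs regioselectivity, retention of the alkene geometry, facial selectivity and freedom from Friedel–Crafts self-condensation: these are secured in turn by the donor aryl group on the alkene, by the ortho phenol that closes on C2 before bond rotation or acyloxonium bridging can intervene, by the tight ion pair (the bromine ortho to the phenol raises its acidity and strengthens the hydrogen bond to the anion), and by the two bromine atoms that block both nucleophilic carbons of ring A and make the methide more electrophilic.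

Step 9
Reactants: 14 (2R,3R,4R)-5,7-bis(benzyloxy)-2-[3,4-bis(benzyloxy)phenyl]-6,8-dibromo-4-methoxychroman-3-yl 3,4,5-tris(benzyloxy)benzoate; 5 (2R,3R)-5,7-bis(benzyloxy)-2-[3,4-bis(benzyloxy)phenyl]-8-bromochroman-3-yl 3,4,5-tris(benzyloxy)benzoate
Product: 15 fully protected dimer: (2R,3R)-epicatechin-(4β→6)-(2R,3R)-epicatechin with benzyl ethers on all eight flavan phenol oxygens, a 3,4,5-tris(benzyloxy)benzoate on each C3 oxygen, bromine at C6 and C8 of the upper unit and at C8 of the lower unit
Conditions: 5 (1.5 equiv), Me3SiOTf (0.3 equiv), 4 Å MS, CH2Cl2, −78 °C to −30 °C; Et3N quench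
Reagents that add atoms: none
Why: Lewis-acid ionisation of the 4-methoxy group gives the ring A-stabilised C4 cation, bridged by the neighbouring 3-O-galloyl carbonyl, which should be opened by C6 of 5 (its C8 being brominated, and ring A of 14 having no free position) anti to the ester to give the 3,4-trans (4β) interflavan bond, a Friedel–Crafts-type flavan C4 arylation.

Step 10
Reactants: 15 fully protected tribromo dimer
Product: 16 procyanidin B-5 3,3'-di-O-gallate
Conditions: H2 (1 atm), Pd(OH)2/C, Et3N (3.3 equiv), THF/MeOH/H2O, rt; filtration under Ar, dilute AcOH, lyophilisation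
Reagents that add atoms: none
Why: Catalytic hydrogenolysis should cleave all fourteen benzyl ethers and, with Et3N taking up HBr, the three aryl C–Br bonds in one operation, leaving the gallate esters, the interflavan bond and all five stereocentres untouched.

**Compound list**

1 | (−)-epicatechin, (2R,3R)-2-(3,4-dihydroxyphenyl)chroman-3,5,7-triol | O[C@@H]1Cc2c(O)cc(O)cc2O[C@@H]1c1ccc(O)c(O)c1 | starting material
2 | (2R,3R)-5,7-bis(benzyloxy)-2-[3,4-bis(benzyloxy)phenyl]chroman-3-ol | O[C@@H]1Cc2c(OCc3ccccc3)cc(OCc3ccccc3)cc2O[C@@H]1c1ccc(OCc2ccccc2)c(OCc2ccccc2)c1 | intermediate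
3 | (2R,3R)-5,7-bis(benzyloxy)-2-[3,4-bis(benzyloxy)phenyl]-8-bromochroman-3-ol | O[C@@H]1Cc2c(OCc3ccccc3)cc(OCc3ccccc3)c(Br)c2O[C@@H]1c1ccc(OCc2ccccc2)c(OCc2ccccc2)c1 | intermediate
4 | 3,4,5-tris(benzyloxy)benzoic acid | OC(=O)c1cc(OCc2ccccc2)c(OCc2ccccc2)c(OCc2ccccc2)c1 | starting material
5 | (2R,3R)-5,7-bis(benzyloxy)-2-[3,4-bis(benzyloxy)phenyl]-8-bromochroman-3-yl 3,4,5-tris(benzyloxy)benzoate | O=C(O[C@@H]1Cc2c(OCc3ccccc3)cc(OCc3ccccc3)c(Br)c2O[C@@H]1c1ccc(OCc2ccccc2)c(OCc2ccccc2)c1)c1cc(OCc2ccccc2)c(OCc2ccccc2)c(OCc2ccccc2)c1 | intermediate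
6 | 3,4-bis(benzyloxy)benzaldehyde | O=Cc1ccc(OCc2ccccc2)c(OCc2ccccc2)c1 | starting material
7 | 4-ethynyl-1,2-bis(benzyloxy)benzene | C#Cc1ccc(OCc2ccccc2)c(OCc2ccccc2)c1 | intermediate
8 | (Z)-2-[3,4-bis(benzyloxy)phenyl]ethenyl 3,4,5-tris(benzyloxy)benzoate | O=C(O/C=C\c1ccc(OCc2ccccc2)c(OCc2ccccc2)c1)c1cc(OCc2ccccc2)c(OCc2ccccc2)c(OCc2ccccc2)c1 | intermediate
9 | 3,5-bis(benzyloxy)phenol | Oc1cc(OCc2ccccc2)cc(OCc2ccccc2)c1 | starting material
10 | 2,4-bis(benzyloxy)-6-hydroxybenzaldehyde | O=Cc1c(O)cc(OCc2ccccc2)cc1OCc1ccccc1 | intermediate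
11 | 2,4-bis(benzyloxy)-3,5-dibromo-6-hydroxybenzaldehyde | O=Cc1c(O)c(Br)c(OCc2ccccc2)c(Br)c1OCc1ccccc1 | intermediate
12 | 3,5-bis(benzyloxy)-2,4-dibromo-6-(dimethoxymethyl)phenol (dimethyl acetal of 11) | COC(OC)c1c(O)c(Br)c(OCc2ccccc2)c(Br)c1OCc1ccccc1 | intermediate (not isolated)
13 | (6E)-3,5-bis(benzyloxy)-2,4-dibromo-6-(methoxymethylidene)cyclohexa-2,4-dien-1-one (4-methoxy ortho-quinone methide) | CO/C=C1/C(=O)C(Br)=C(OCc2ccccc2)C(Br)=C1OCc1ccccc1 | intermediate (not isolated)
14 | (2R,3R,4R)-5,7-bis(benzyloxy)-2-[3,4-bis(benzyloxy)phenyl]-6,8-dibromo-4-methoxychroman-3-yl 3,4,5-tris(benzyloxy)benzoate (2,3-cis, 4-OMe cis to the ester) | O=C(O[C@@H]1[C@H](OC)c2c(OCc3ccccc3)c(Br)c(OCc3ccccc3)c(Br)c2O[C@@H]1c1ccc(OCc2ccccc2)c(OCc2ccccc2)c1)c1cc(OCc2ccccc2)c(OCc2ccccc2)c(OCc2ccccc2)c1 | intermediate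
15 | fully protected dimer: epicatechin-(4β→6)-epicatechin, fourteen benzyl ethers, two 3,4,5-tris(benzyloxy)benzoates at the C3 oxygens, Br at C6 and C8 (upper) and C8 (lower) | O=C(O[C@@H]1[C@@H](c2c(OCc3ccccc3)c(Br)c3c(c2OCc2ccccc2)C[C@@H](OC(=O)c2cc(OCc4ccccc4)c(OCc4ccccc4)c(OCc4ccccc4)c2)[C@@H](c2ccc(OCc4ccccc4)c(OCc4ccccc4)c2)O3)c2c(OCc3ccccc3)c(Br)c(OCc3ccccc3)c(Br)c2O[C@@H]1c1ccc(OCc2ccccc2)c(OCc2ccccc2)c1)c1cc(OCc2ccccc2)c(OCc2ccccc2)c(OCc2ccccc2)c1 | intermediate
16 | procyanidin B-5 3,3'-di-O-gallate, (−)-epicatechin 3-O-gallate-(4β→6)-(−)-epicatechin 3-O-gallate | O=C(O[C@@H]1[C@@H](c2c(O)cc3c(c2O)C[C@@H](OC(=O)c2cc(O)c(O)c(O)c2)[C@@H](c2ccc(O)c(O)c2)O3)c2c(O)cc(O)cc2O[C@@H]1c1ccc(O)c(O)c1)c1cc(O)c(O)c(O)c1 | target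

**Totals and risks**

Total step count: 10. Longest linear sequence: 5 steps (for example steps 1, 2, 3, 9, 10; the other two branches are equally long).

Steps most likely to fail:

Step 8. The addition may turn stepwise, so that the cation at C2 lives long enough for bond rotation or bridging by the ester carbonyl and the 2,3-cis relationship is lost. The chiral anion may also give weak facial control, or the enol ester may be protonated and oligomerise. The fallback uses known chemistry and sets out from 2. Benzylic oxidation with DDQ in CH2Cl2/MeOH should give the 4β-methoxy alcohol F1. NBS (2.1 equiv) should then brominate C8 and C6 to the dibromide F2. Steglich esterification with 4 should give the ester F3, the C4 epimer of 14. F3 takes the place of 14 under the conditions of step 9 and comes back to the route at 15.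

Step 9. Capture of the hindered C4 cation, which is less stabilised because of the two bromines, by the weakly nucleophilic C6 of 5 may be too slow, so that proton loss to the flav-3-ene or return of methanol takes over. The fallback gives up the de novo, doubly blocked electrophile for one derived from the chiral pool with a single bromine, the kind of partner with precedent in procyanidin couplings. It sets out from 3. DDQ in CH2Cl2/MeOH should give the 8-bromo-4β-methoxy alcohol F4. Steglich esterification with 4 should give the ester F5. Coupling of F5 with an excess of 5 (3 equiv, surplus recovered; Me3SiOTf, CH2Cl2, −78 °C) should give the dibromo dimer F6. F6 is hydrogenolysed under the conditions of step 10 and comes back to the route at 16.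

Step 5. Markovnikov addition, alkyne dimerisation or erosion of the Z geometry would pass the wrong alkene into step 8 and end in the 2,3-trans series. The fallback sets out from 7. Rhodium-catalysed trans-hydroboration ([RhCl(C8H12)]2, monovalent rhodium, P(i-Pr)3, pinacolborane, Et3N, cyclohexane, rt) should give the (Z)-alkenyl pinacol boronate F7. Oxidative C–O coupling of F7 with 4, mediated by Cu(OAc)2 (divalent copper) with Et3N, 4 Å MS and air in CH2Cl2 (Chan–Lam type, with retention of the alkene geometry), comes back to the route at 8.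

Further compounds
F1 | step 8 | (2R,3R,4S)-5,7-bis(benzyloxy)-2-[3,4-bis(benzyloxy)phenyl]-4-methoxychroman-3-ol (4-OMe trans to 3-OH) | O[C@@H]1[C@@H](OC)c2c(OCc3ccccc3)cc(OCc3ccccc3)cc2O[C@@H]1c1ccc(OCc2ccccc2)c(OCc2ccccc2)c1
F2 | step 8 | (2R,3R,4S)-5,7-bis(benzyloxy)-2-[3,4-bis(benzyloxy)phenyl]-6,8-dibromo-4-methoxychroman-3-ol | O[C@@H]1[C@@H](OC)c2c(OCc3ccccc3)c(Br)c(OCc3ccccc3)c(Br)c2O[C@@H]1c1ccc(OCc2ccccc2)c(OCc2ccccc2)c1
F3 | step 8 | (2R,3R,4S)-5,7-bis(benzyloxy)-2-[3,4-bis(benzyloxy)phenyl]-6,8-dibromo-4-methoxychroman-3-yl 3,4,5-tris(benzyloxy)benzoate (C4 epimer of 14) | O=C(O[C@@H]1[C@@H](OC)c2c(OCc3ccccc3)c(Br)c(OCc3ccccc3)c(Br)c2O[C@@H]1c1ccc(OCc2ccccc2)c(OCc2ccccc2)c1)c1cc(OCc2ccccc2)c(OCc2ccccc2)c(OCc2ccccc2)c1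
F4 | step 9 | (2R,3R,4S)-5,7-bis(benzyloxy)-2-[3,4-bis(benzyloxy)phenyl]-8-bromo-4-methoxychroman-3-ol | O[C@@H]1[C@@H](OC)c2c(OCc3ccccc3)cc(OCc3ccccc3)c(Br)c2O[C@@H]1c1ccc(OCc2ccccc2)c(OCc2ccccc2)c1
F5 | step 9 | (2R,3R,4S)-5,7-bis(benzyloxy)-2-[3,4-bis(benzyloxy)phenyl]-8-bromo-4-methoxychroman-3-yl 3,4,5-tris(benzyloxy)benzoate | O=C(O[C@@H]1[C@@H](OC)c2c(OCc3ccccc3)cc(OCc3ccccc3)c(Br)c2O[C@@H]1c1ccc(OCc2ccccc2)c(OCc2ccccc2)c1)c1cc(OCc2ccccc2)c(OCc2ccccc2)c(OCc2ccccc2)c1
F6 | step 9 | protected dimer as 15 but with Br only at C8 of the upper unit and C8 of the lower unit | O=C(O[C@@H]1[C@@H](c2c(OCc3ccccc3)c(Br)c3c(c2OCc2ccccc2)C[C@@H](OC(=O)c2cc(OCc4ccccc4)c(OCc4ccccc4)c(OCc4ccccc4)c2)[C@@H](c2ccc(OCc4ccccc4)c(OCc4ccccc4)c2)O3)c2c(OCc3ccccc3)cc(OCc3ccccc3)c(Br)c2O[C@@H]1c1ccc(OCc2ccccc2)c(OCc2ccccc2)c1)c1cc(OCc2ccccc2)c(OCc2ccccc2)c(OCc2ccccc2)c1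
F7 | step 5 | 2-[(Z)-2-[3,4-bis(benzyloxy)phenyl]ethenyl]-4,4,5,5-tetramethyl-1,3,2-dioxaborolane | CC1(C)OB(/C=C\c2ccc(OCc3ccccc3)c(OCc3ccccc3)c2)OC1(C)C
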